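**Retrosynthetic overview**
- Target ⇐ its tert-butyl ester ⇐ C-acylation (O-acylation, then O→C acyl shift) of (6R)-4-hydroxy-6-methyl-5,6-dihydropyran-2-one with a C9 acid; the ring–acyl bond is the last C–C bond.
- Key bond: the α-carbon of the future acid to the alkene carbon. An α-bromo ester serves as an enolonium (α-carbonyl cation) equivalent and is coupled with an (E)-alkenylzirconium; a chiral nickel catalyst converges both bromide epimers to the 2S centre and fixes the E-alkene.
- Alkenyl partner: (4R)-4-methylhept-6-ynoic acid from (R)-citronellal (Ohira–Bestmann alkynylation, then ozonolysis/chlorite oxidation of the isopropylidene end).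
- Electrophile: tert-butyl 2-bromo-(4S)-4-methylhexanoate from tert-butyl acetate and (S)-1-iodo-2-methylbutane.
- Rings: the only ring (the dihydropyranone) is not built; it is carried from 4-hydroxy-6-methyl-2-pyrone, with C6 set by asymmetric hydrogenation before the acylation.

Assumption: in the catalyst-controlled step 6 the ligand antipode written is the one expected to give the drawn configuration; the sense is checked on the first run and the mirror-image ligand is used if it is reversed. In step 5, also catalyst-controlled, a check of the sense on the first run settles the choice of ligand enantiomer.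

**Step 1**
Reactants: 1 (R)-citronellal
Product: 2 (4R)-4,8-dimethylnon-7-en-1-yne
Conditions: dimethyl (1-diazo-2-oxopropyl)phosphonate (1.2 equiv), K2CO3 (2 equiv), MeOH, 0 °C → rt, 12 h
Reagents that add atoms: dimethyl (1-diazo-2-oxopropyl)phosphonate (Ohira–Bestmann reagent), CC(=O)C(=[N+]=[N-])P(=O)(OC)OC
Why: Seyferth–Gilbert homologation in the Ohira–Bestmann variant: methanolysis of the reagent gives the diazomethylphosphonate anion, which olefinates the aldehyde and loses N2 to give the terminal alkyne; the stereocentre is β to the aldehyde and is not touched by K2CO3/MeOH.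

**Step 2**
Reactants: 2 (4R)-4,8-dimethylnon-7-en-1-yne
Product: 4 (4R)-4-methylhept-6-ynoic acid, via (4R)-4-methylhept-6-ynal 3 (not isolated)
Conditions: O3 (1.05 equiv, metered), MeCN/H2O 9:1, 0 °C; then NaClO2 (1.5 equiv), NaH2PO4, 0 °C → rt
Reagents that add atoms: ozone, [O-][O+]=O; sodium chlorite, [Na+].[O-]Cl=O
Why: Chemoselective ozonolysis (the electron-rich trisubstituted alkene reacts orders of magnitude faster than the terminal alkyne) in aqueous acetonitrile, where water traps the carbonyl oxide to give aldehyde, acetone and H2O2 directly, followed in the same pot by Pinnick chlorite oxidation with the H2O2 as hypochlorite scavenger; the stereocentre is remote and untouched.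

**Step 3**
Reactants: 5 tert-butyl acetate; 6 (S)-1-iodo-2-methylbutane
Product: 8 tert-butyl (4S)-4-methylhexanoate, via lithium enolate of tert-butyl acetate 7 (not isolated)
Conditions: LiN(i-Pr)2 (1.5 equiv), 5 (1.6 equiv), THF, −78 °C; then 6 (1.0 equiv), DMPU, −78 → 23 °C, 12 h
Reagents that add atoms: none
Why: SN2 enolate alkylation: the lithium enolate of tert-butyl acetate is stable to room temperature and displaces the primary iodide in THF/DMPU; the stereocentre of 6 is β to the reacting carbon and is carried through unchanged.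

**Step 4**
Reactants: 8 tert-butyl (4S)-4-methylhexanoate
Product: 10 tert-butyl (2RS,4S)-2-bromo-4-methylhexanoate, via lithium enolate of the hexanoate 9 (not isolated)
Conditions: LiN(i-Pr)2 (1.1 equiv), THF, −78 °C; cannulated into BrCl2C–CCl2Br (1.2 equiv), THF, −78 °C
Reagents that add atoms: 1,2-dibromo-1,1,2,2-tetrachloroethane, ClC(Cl)(Br)C(Cl)(Cl)Br
Why: Electrophilic α-bromination of a kinetic ester enolate (inverse addition suppresses proton exchange and dibromination); both C2 epimers form, which does not matter because step 5 is stereoconvergent.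

**Step 5 (key step)**
Reactants: 4 (4R)-4-methylhept-6-ynoic acid (1.3 equiv); 10 tert-butyl (2RS,4S)-2-bromo-4-methylhexanoate (1.0 equiv)
Product: 12 (4R,6E,8S)-9-tert-butoxy-4-methyl-8-[(2S)-2-methylbutyl]-9-oxonon-6-enoic acid, via (E)-alkenylzirconocene zirconium carboxylate 11 (not isolated)
Conditions: Cp2Zr(H)Cl (2.1 equiv per 4), THF, rt, 30 min; then 10, NiCl2·glyme (5 mol%), Ph-BOX (6.5 mol%, one enantiomer, chosen to deliver the 8S centre), DME, 10 °C, 24 h; 1 M HCl
Reagents that add atoms: none
Why: Proposed new method: the first equivalent of Cp2Zr(H)Cl converts CO2H into an inert zirconocene carboxylate (H2 lost) and the second adds syn across the terminal alkyne to give the (E)-alkenylzirconocene; the bis(oxazoline)nickel catalyst abstracts bromine from either C2 epimer of 10 to the same planar α-ester radical (the enolonium-equivalent carbon), which is captured by the chiral alkenylnickel species, and reductive elimination sets the new centre (C8 of 12, S) under catalyst control with retention of the E geometry and without base, so the β,γ-unsaturated ester neither epimerises nor conjugates; closest known reaction types are the nickel/bis(oxazoline)-catalysed stereoconvergent alkenylation of racemic α-bromo ketones with alkenylzirconium reagents and the nickel-catalysed Hiyama alkenylation of racemic α-bromo esters.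

**Step 6**
Reactants: 13 4-hydroxy-6-methyl-2H-pyran-2-one
Product: 14 (6R)-4-hydroxy-6-methyl-5,6-dihydro-2H-pyran-2-one
Conditions: [Ru(OAc)2((S)-MeO-BIPHEP)] (0.5 mol%), HBF4·OEt2 (1 mol%), H2 (60 bar), MeOH, 60 °C; recrystallise
Reagents that add atoms: none
Why: Asymmetric hydrogenation of a 4-hydroxy-2-pyrone: the cationic ruthenium–biaryl diphosphine catalyst reduces only the 5,6-double bond (the enolised β-keto lactone is left), the atropisomeric ligand selects the face and sets C6 as R, and recrystallisation raises the ee.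

**Step 7**
Reactants: 12 (4R,6E,8S)-9-tert-butoxy-4-methyl-8-[(2S)-2-methylbutyl]-9-oxonon-6-enoic acid; 14 (6R)-4-hydroxy-6-methyl-5,6-dihydro-2H-pyran-2-one
Product: 16 tert-butyl (2S,3E,6R)-9-[(6R)-4-hydroxy-6-methyl-2-oxo-5,6-dihydro-2H-pyran-3-yl]-6-methyl-2-[(2S)-2-methylbutyl]-9-oxonon-3-enoate, via enol ester 15 (not isolated)
Conditions: DCC (1.1 equiv), DMAP (1.2 equiv), CH2Cl2, 0 °C → rt, 18 h
Reagents that add atoms: none
Why: Steglich-type O-acylation of the enol of 14 by the DCC-activated acid, then DMAP-mediated O→C acyl migration (Fries-type rearrangement through the acylpyridinium/enolate pair) to the chelated 3-acyl tricarbonyl, the thermodynamic sink; no stereocentre is involved and the tert-butyl ester is inert.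

**Step 8**
Reactants: 16 tert-butyl (2S,3E,6R)-9-[(6R)-4-hydroxy-6-methyl-2-oxo-5,6-dihydro-2H-pyran-3-yl]-6-methyl-2-[(2S)-2-methylbutyl]-9-oxonon-3-enoate
Product: 17 (2S,3E,6R)-9-[(6R)-4-hydroxy-6-methyl-2-oxo-5,6-dihydro-2H-pyran-3-yl]-6-methyl-2-[(2S)-2-methylbutyl]-9-oxonon-3-enoic acid
Conditions: CF3CO2H/CH2Cl2 1:4, 0 °C → rt, 2 h
Reagents that add atoms: none
Why: Acidolysis of the tert-butyl ester (E1 loss of isobutene); the acid-stable 3-acyl-4-hydroxy-dihydropyranone, the E-alkene and the α-stereocentre are untouched because no base is present.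

**Compound list**
1 | (R)-citronellal, (3R)-3,7-dimethyloct-6-enal | C[C@H](CCC=C(C)C)CC=O | starting material
2 | (4R)-4,8-dimethylnon-7-en-1-yne | C#CC[C@H](C)CCC=C(C)C | intermediate
3 | (4R)-4-methylhept-6-ynal (not isolated) | C#CC[C@H](C)CCC=O | intermediate
4 | (4R)-4-methylhept-6-ynoic acid | C#CC[C@H](C)CCC(=O)O | intermediate
5 | tert-butyl acetate | CC(=O)OC(C)(C)C | starting material
6 | (S)-1-iodo-2-methylbutane | CC[C@H](C)CI | starting material
7 | lithium enolate of tert-butyl acetate (not isolated) | [Li]OC(=C)OC(C)(C)C | intermediate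
8 | tert-butyl (4S)-4-methylhexanoate | CC[C@H](C)CCC(=O)OC(C)(C)C | intermediate
9 | lithium enolate of tert-butyl (4S)-4-methylhexanoate (not isolated) | CC[C@H](C)CC=C(O[Li])OC(C)(C)C | intermediate
10 | tert-butyl (2RS,4S)-2-bromo-4-methylhexanoate, both C2 epimers | CC[C@H](C)CC(Br)C(=O)OC(C)(C)C | intermediate
11 | chlorozirconocene (4R,6E)-7-(chlorozirconocenyl)-4-methylhept-6-enoate (not isolated; Cp rings written σ-bonded in the SMILES) | Cl[Zr](C1C=CC=C1)(C1C=CC=C1)/C=C/C[C@H](C)CCC(=O)O[Zr](Cl)(C1C=CC=C1)C1C=CC=C1 | intermediate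
12 | (4R,6E,8S)-9-tert-butoxy-4-methyl-8-[(2S)-2-methylbutyl]-9-oxonon-6-enoic acid | CC[C@H](C)C[C@@H](/C=C/C[C@H](C)CCC(=O)O)C(=O)OC(C)(C)C | intermediate
13 | 4-hydroxy-6-methyl-2H-pyran-2-one | CC1=CC(O)=CC(=O)O1 | starting material
14 | (6R)-4-hydroxy-6-methyl-5,6-dihydro-2H-pyran-2-one | C[C@@H]1CC(O)=CC(=O)O1 | intermediate
15 | 1-tert-butyl 9-[(6R)-6-methyl-2-oxo-5,6-dihydro-2H-pyran-4-yl] (2S,3E,6R)-6-methyl-2-[(2S)-2-methylbutyl]non-3-enedioate (not isolated) | CC[C@H](C)C[C@@H](/C=C/C[C@H](C)CCC(=O)OC1=CC(=O)O[C@H](C)C1)C(=O)OC(C)(C)C | intermediate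
16 | tert-butyl (2S,3E,6R)-9-[(6R)-4-hydroxy-6-methyl-2-oxo-5,6-dihydro-2H-pyran-3-yl]-6-methyl-2-[(2S)-2-methylbutyl]-9-oxonon-3-enoate | CC[C@H](C)C[C@@H](/C=C/C[C@H](C)CCC(=O)C1=C(O)C[C@@H](C)OC1=O)C(=O)OC(C)(C)C | intermediate
17 | (2S,3E,6R)-9-[(6R)-4-hydroxy-6-methyl-2-oxo-5,6-dihydro-2H-pyran-3-yl]-6-methyl-2-[(2S)-2-methylbutyl]-9-oxonon-3-enoic acid (CNP0241663.1) | CC[C@H](C)C[C@@H](/C=C/C[C@H](C)CCC(=O)C1=C(O)C[C@@H](C)OC1=O)C(=O)O | target

**Step count**
Total steps: 8. Longest linear sequence: 5 steps (steps 1, 2, 5, 7, 8).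

**Three steps most likely to fail**

Step 5 is the riskiest. It extends the alkenylzirconium coupling from α-bromo ketones to a tert-butyl α-bromo ester, carries the acid through as a zirconium carboxylate, and relies on catalyst control for the new centre. The fallback sets out from 4 and comes back at 12; it replaces the zirconium nucleophile by an isolated alkenylsilane and protects the acid. Compound 4 is esterified (MeOH, cat. H2SO4) to methyl (4R)-4-methylhept-6-ynoate F1. Hydrosilylation with HSi(OMe)3 (Pt2(dvds)3, P(t-Bu)3, THF) gives methyl (4R,6E)-4-methyl-7-(trimethoxysilyl)hept-6-enoate F2. Stereoconvergent Hiyama coupling of F2 with 10 (NiCl2·glyme, (S,S)-N,N'-dimethyl-1,2-diphenylethane-1,2-diamine, tetrabutylammonium difluorotriphenylsilicate, dioxane, rt) gives 1-tert-butyl 9-methyl (2S,3E,6R)-6-methyl-2-[(2S)-2-methylbutyl]non-3-enedioate F3. Me3SnOH (1,2-dichloroethane, 80 °C) then cleaves only the unhindered methyl ester, without epimerisation, to give 12.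

Step 7 can stall at the enol ester 15 or give low yields in the O→C shift. The fallback sets out from 12 and comes back at 16; it builds the ring onto the acyl chain instead of acylating a preformed ring. Compound 12 is condensed with Meldrum's acid (DCC, DMAP, CH2Cl2) to tert-butyl (2S,3E,6R)-9-(2,2-dimethyl-4,6-dioxo-1,3-dioxan-5-ylidene)-9-hydroxy-6-methyl-2-[(2S)-2-methylbutyl]non-3-enoate F4. Heating F4 with commercial ethyl (R)-3-hydroxybutanoate (C[C@@H](O)CC(=O)OCC) in toluene at 80 °C traps the acylketene as 1-tert-butyl 11-[(2R)-4-ethoxy-4-oxobutan-2-yl] (2S,3E,6R)-6-methyl-2-[(2S)-2-methylbutyl]-9-oxoundec-3-enedioate F5. Dieckmann cyclisation of the β-keto ester anion onto the ethyl ester (Bu4NF, THF, rt) closes the ring to 16; C6 then comes from the chiral pool, and β-elimination of the acyloxy group is the side reaction to watch.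

Step 6 may give insufficient ee, the wrong sense, or over-reduction of the β-keto lactone. The fallback sets out from 5 and comes back at 14; it takes C6 from the chiral pool instead of from a catalyst. The lithium enolate 7 (3.5 equiv, made from 5) undergoes crossed Claisen condensation with ethyl (R)-3-hydroxybutanoate (THF, −78 → −20 °C) to give tert-butyl (5R)-5-hydroxy-3-oxohexanoate F6. CF3CO2H in CH2Cl2 removes the tert-butyl group and the δ-hydroxy-β-keto acid lactonises to 14.

**Further compounds**
F1 | step 5 | methyl (4R)-4-methylhept-6-ynoate | C#CC[C@H](C)CCC(=O)OC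
F2 | step 5 | methyl (4R,6E)-4-methyl-7-(trimethoxysilyl)hept-6-enoate | CO[Si](OC)(OC)/C=C/C[C@H](C)CCC(=O)OC
F3 | step 5 | 1-tert-butyl 9-methyl (2S,3E,6R)-6-methyl-2-[(2S)-2-methylbutyl]non-3-enedioate | CC[C@H](C)C[C@@H](/C=C/C[C@H](C)CCC(=O)OC)C(=O)OC(C)(C)C
F4 | step 7 | tert-butyl (2S,3E,6R)-9-(2,2-dimethyl-4,6-dioxo-1,3-dioxan-5-ylidene)-9-hydroxy-6-methyl-2-[(2S)-2-methylbutyl]non-3-enoate | CC[C@H](C)C[C@@H](/C=C/C[C@H](C)CCC(O)=C1C(=O)OC(C)(C)OC1=O)C(=O)OC(C)(C)C
F5 | step 7 | 1-tert-butyl 11-[(2R)-4-ethoxy-4-oxobutan-2-yl] (2S,3E,6R)-6-methyl-2-[(2S)-2-methylbutyl]-9-oxoundec-3-enedioate | CC[C@H](C)C[C@@H](/C=C/C[C@H](C)CCC(=O)CC(=O)O[C@H](C)CC(=O)OCC)C(=O)OC(C)(C)C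
F6 | step 6 | tert-butyl (5R)-5-hydroxy-3-oxohexanoate | C[C@@H](O)CC(=O)CC(=O)OC(C)(C)C
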